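In a one-step world of growth, a living end adds free monomer while any remains, but this flask gives it a second step that stops it.

    2 initiator → spent initiator (k1 = 5.57 M⁻¹ s⁻¹)
    protic impurity + free monomer → quenched substrate (k2 = 0.244 M⁻¹ s⁻¹)
    free monomer + initiator → living end + monomer in chains (k3 = 0.313 M⁻¹ s⁻¹)
    free monomer + living end → monomer in chains + living end, rate k4*[living end]*[free monomer] (k4 = 11.1 M⁻¹ s⁻¹)
    living end + transfer agent → dead chain (k5 = 15.3 M⁻¹ s⁻¹)

free monomer 0.10 M; transfer agent 3.00 mM; protic impurity 0.0500 M; initiator 1.4 mM; time 2.5 min

- average number of monomer units in a chain (chains begun, living or dead) at 2.5 min
- part of the free monomer that has reacted at 2.5 min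

- where a step has two of a species, its rate is k times that concentration squared, and two are used at each turn
- the average divides the monomer in chains by the number of chains begun, living and dead together
- run time (flask): 2.5 min

Which clock do you start first?

The living end's. Against transfer agent at its charge, its mean life in the flask is 21.8 s. This treats stopping as pseudo-first-order.

What do you count in that life?

Turnovers. I define r, the turnover ratio 242 M⁻¹: growth steps per living end, per unit concentration of free monomer, before transfer agent stops it. At the monomer charge, r gives 24.2 turnovers.

Does the run outlast a chain?

Yes. The run is longer than that mean life, so I count finished chains.

But your free monomer stays at its charge. Does it?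

No, and this is the weak spot. Protic impurity has a half-life of 0.47 min by its reaction with free monomer alone, free monomer taken as charged, and that is shorter than the run, so free monomer falls while chains grow. Each protic impurity takes one free monomer. The charge of protic impurity is smaller than that of free monomer, so this loss by itself takes free monomer down by at most that charge, to 0.0500 M.

Which level do you use, then?

The midpoint of that fall, 0.0750 M. My average is 18.1 units per chain. That is a rough mean, and I do not reckon conversion.

What does the forecast say?

It says 18, within 15 to 21, and a conversion of 61%, within 56% to 66%. Its grounds begin: “Most of the monomer is lost to the large excess of protic impurity”.

The flask gives 18.1 units per chain and a conversion of 62.0%, and with the protic impurity step struck out, conversion is 28.0%. Divided by r, the average reads as a free monomer level of 75.0% of charge, which the flask passed between 82.4% at 0.250 min and 49.3% at 1.25 min. The neighbour flask with 0.12 M of protic impurity has the same r. Its charge of protic impurity is larger than its charge of free monomer, so I take the midpoint between that monomer charge and zero, 0.0500 M, and r gives 12.1. Its chains averaged 11.9.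

The constants used here are assumed.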